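What was left over in Wednesday's run started my reckoning. After 60.0 min it held 3.1% starting material and 35.7% target, so 61.2% of the charge stood unseen. Tuesday's run, with about a quarter of that catalyst, left the same 3.1% of starting material at 60.0 min. Starting material therefore fell without regard to the catalyst.

| flask | starting material | catalyst | remark | time |
|---|---|---|---|---|
| Tuesday's | 0.12 M | 0.054 mol% | run made earlier |  |
| Wednesday's | 0.12 M | 0.23 mol% | run made earlier |  |
| north | 0.12 M | 0.08 mol% |  | 1.5 h |
| south-east | 0.12 M | 0.15 mol% |  | 1.5 h |
| west | 0.12 M | 0.3 mol% |  | 1.5 h |

- Tuesday's (time / min: target / %, starting material / %): 5.00: 0.7, 71.6; 12.0: 1.0, 47.2; 25.0: 3.1, 20.1; 60.0: 10.8, 3.1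
- Wednesday's (time / min: target / %, starting material / %): 8.00: 2.2, 60.4; 20.0: 7.7, 28.6; 40.0: 22.2, 8.8; 60.0: 35.7, 3.1

(scatter of a reading: 0.5 percentage points)

* amount of target at the end, in percent of the starting material charged for north, south-east, west, in this order
* how the row runs (rises, then falls / rises all the way / hardly changes / falls all the way / falls, then rises)

- "hardly changes" means that all values lie within two and a half points (for a concentration: within two and a half percent of the largest)

I read two times. The lifetime of starting material, τ_A, came from Tuesday's first and last readings as 17.5 min. The lifetime of the unseen pool, τ_I, is its mean size over the rate at which target grew. Wednesday's last two readings gave 96.4 min. Tuesday's gave 370 min, longer by 3.84 times, for 4.26 times less catalyst. So I took the pool's loss as pseudo-first-order, with τ_I inverse to the loading.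

For north that made τ_I 277 min. Because τ_A is far shorter, it enters only as a delay. I defined x, the lifetimes served, as the run time less τ_A, over τ_I. North got 0.261. The converted share is one minus e^(−x), so I expected 23.0% target there, and a row that rises with loading.

The forecast said 24%, 39% and 61%, a row that rises all the way, from “SM → I (uncatalysed), then I → target (catalysed)”. Its north differs from mine.

The flasks gave 24.2%, 40.1% and 62.6%; the row rises all the way.

    catalyst + intermediate → catalyst + target (k = 0.700 L mol⁻¹ s⁻¹)
    2 starting material → homo dimer (k = 4.50 × 10⁻⁴ L mol⁻¹ s⁻¹)
    starting material → intermediate (k = 9.90 × 10⁻⁴ s⁻¹)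

In north, the half-life of starting material by its own step was 0.19 h, and that of intermediate by the catalysed step was 2.9 h, 14.7 times longer. At 1.50 h, north held 0.430% starting material, 70.2% intermediate and 5.09% homo dimer. Taken from that half-life instead of the readings, x in north was not my 0.261 but 0.292. West, with more catalyst, had an x of 1.10; one minus e^(−x), taken of the charge less homo dimer, is 63.2%, and west stood at 62.6% target.

(The data are simulated for substances that don't exist; the scatter is artificial.)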